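**Retrosynthetic overview**

- The target ⇒ (remove acetate) the (R)-2'-hydroxy quinone ⇒ (reverse oxidative dealkylation) (R)-5,7-dimethoxy-2-tridecyl-2,3-dihydrobenzofuran. The feature used: quinone carbonyl carbon C1 (between methoxy-bearing C2 and chain-bearing C6), C6, chain carbons C1' (CH2) and C2' (CH–O) and the C2' oxygen are the furan atoms C7a, C3a, C3, C2 and O1; C4=O is masked as the 5-OMe.
- The dihydrobenzofuran ⇒ 1-iodo-2,4-dimethoxybenzene + (R)-1,2-epoxypentadecane by a palladium/norbornene (Catellani-type) annulation: C6–C1' at the free ortho C–H, C1–O at the C–I carbon. The dihydrofuran ring is the only ring formed in the route and is opened again by the oxidation.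
- The epoxide ⇒ (R)-epichlorohydrin + dodecylmagnesium bromide (C3 + C12); the single stereocentre is bought and none of its bonds is broken afterwards.

Key step: step 3

Remark on the chemistry: quinone atoms are numbered C1 (carbonyl between C2–OMe and C6), C4 (second carbonyl), chain C1' (CH2) and C2' (stereocentre); the target SMILES corresponds to (R) at C2'.

**Step 1**
Reactants: 1 dodecylmagnesium bromide (commercial solution in Et2O); 2 (R)-epichlorohydrin [(R)-2-(chloromethyl)oxirane]
Product: 3 (R)-1-chloropentadecan-2-ol
Conditions: CuI (10 mol%), THF, −40 to −20 °C, slow addition of 1; then 1 M aq. HCl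
Reagents that add atoms: none
Why: Copper-catalysed Grignard opening of an epoxide, in which the alkylcopper species attacks the unhindered epoxide CH2 in SN2 fashion, so the C–O bond at the stereocentre is untouched (descriptor stays R) and the cold magnesium chloroalkoxide does not close to an epoxide that could add a second equivalent.

**Step 2**
Reactants: 3 (R)-1-chloropentadecan-2-ol
Product: 4 (R)-1,2-epoxypentadecane [(R)-2-tridecyloxirane]
Conditions: powdered NaOH, Et2O, rt
Reagents that add atoms: none
Why: Intramolecular Williamson etherification (3-exo-tet), in which the alkoxide on the stereocentre displaces chloride at the primary carbon, so the configuration is retained.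

**Step 3**
Reactants: 4 (R)-1,2-epoxypentadecane (1.5 equiv); 5 1-iodo-2,4-dimethoxybenzene (1.0 equiv)
Product: 6 (R)-5,7-dimethoxy-2-tridecyl-2,3-dihydrobenzofuran
Conditions: Pd(OAc)2 (5 mol%), RuPhos (2-dicyclohexylphosphino-2',6'-diisopropoxybiphenyl, 10 mol%), isopropyl 5-norbornene-2-carboxylate (50 mol%), K2CO3 (1.5 equiv), DMF, 100 °C, Ar
Reagents that add atoms: none
Why: This is the known palladium/norbornene cooperative (Catellani-type) annulation of aryl iodides with epoxides to 2,3-dihydrobenzofurans, applied to a 2-alkoxy aryl iodide and an aliphatic terminal epoxide. Zerovalent palladium inserts into the C–I bond of 5, the norbornene inserts, and palladation of the only ortho C–H (future quinone C6) gives the five-membered aryl–norbornyl palladacycle of divalent palladium; this opens the epoxide at its CH2 carbon to reach tetravalent palladium, and reductive elimination forms the C6–C1' bond. Beta-carbon elimination then expels the norbornene and the pendant alkoxide binds the metal, giving a six-membered oxapalladacycle (Pd, C1, C6, C1', C2', O) of divalent palladium. The dihydrofuran ring closes by C(aryl)–O reductive elimination from that palladacycle, an intramolecular etherification at the former C–I carbon that the bulky, electron-rich RuPhos favours and that returns zerovalent palladium. No stereocentre is created: C2' is the epoxide CH carbon, whose C–O bond is never broken, so the (R) configuration of 4 is carried over unchanged. The step needs attack at the terminal epoxide carbon, a single ortho alkylation, and C–O closure instead of beta-hydride loss from the alkoxide; these are secured, in that order, by the unhindered CH2, by the 2-methoxy group that blocks the second ortho site and drives norbornene extrusion, and by the biaryl phosphine.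

**Step 4**
Reactants: 6 (R)-5,7-dimethoxy-2-tridecyl-2,3-dihydrobenzofuran
Product: 7 (R)-2-(2-hydroxypentadecyl)-6-methoxy-1,4-benzoquinone
Conditions: (NH4)2Ce(NO3)6 (2.5 equiv), MeCN–H2O 2:1, 0 °C, short reaction time
Reagents that add atoms: water, O
Why: Oxidative dealkylation of a para-dialkoxyarene by tetravalent cerium, in which water adds to the oxidised ring at C7a and C5 and the aryl–oxygen bonds break, so methanol leaves from C5, the ring oxygen stays on C2' as the free hydroxyl with (R) intact, and the para relationship of O1 and the 5-OMe directs formation of the 1,4-quinone that keeps the 7-OMe.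

**Step 5**
Reactants: 7 (R)-2-(2-hydroxypentadecyl)-6-methoxy-1,4-benzoquinone
Product: 8 (R)-1-(5-methoxy-3,6-dioxocyclohexa-1,4-dien-1-yl)pentadecan-2-yl acetate
Conditions: Ac2O (3 equiv), pyridine (5 equiv), DMAP (5 mol%), CH2Cl2, 0 °C
Reagents that add atoms: acetic anhydride, CC(=O)OC(C)=O
Why: Nucleophile-catalysed O-acylation of a secondary alcohol, which does not touch the C2'–O bond and so retains (R), run cold and briefly because the methoxyquinone is only moderately electrophilic toward pyridine bases.

**Compound list**

1 | dodecylmagnesium bromide | CCCCCCCCCCCC[Mg]Br | starting material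
2 | (R)-epichlorohydrin | ClC[C@H]1CO1 | starting material
3 | (R)-1-chloropentadecan-2-ol | CCCCCCCCCCCCC[C@@H](O)CCl | intermediate
4 | (R)-1,2-epoxypentadecane | CCCCCCCCCCCCC[C@@H]1CO1 | intermediate
5 | 1-iodo-2,4-dimethoxybenzene | COc1ccc(I)c(OC)c1 | starting material
6 | (R)-5,7-dimethoxy-2-tridecyl-2,3-dihydrobenzofuran | CCCCCCCCCCCCC[C@@H]1Cc2cc(OC)cc(OC)c2O1 | intermediate
7 | (R)-2-(2-hydroxypentadecyl)-6-methoxy-1,4-benzoquinone | CCCCCCCCCCCCC[C@@H](O)CC1=CC(=O)C=C(OC)C1=O | intermediate
8 | (R)-1-(5-methoxy-3,6-dioxocyclohexa-1,4-dien-1-yl)pentadecan-2-yl acetate | CCCCCCCCCCCCC[C@H](CC1=CC(=O)C=C(OC)C1=O)OC(C)=O | target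

**Step count**

Total steps: 5. Longest linear sequence: 5 steps (1 + 2 → 3 → 4 → 6 → 7 → 8; 5 is bought and enters at step 3).

**Steps most likely to fail**

Step 3. The secondary palladium alkoxide may lose a beta-hydride (ketone formation with ipso reduction) faster than it undergoes C–O reductive elimination. The aryl palladium species may also terminate at the ipso carbon before ortho alkylation, or iodide may open and rearrange the epoxide. The fallback forms the same two bonds stepwise; it sets out from epoxide 4 and comes back at 6. Commercial 1-bromo-3,5-dimethoxybenzene and Mg in THF give 3,5-dimethoxyphenylmagnesium bromide F1. With CuI (10 mol%) at −30 °C, followed by a dilute HCl quench, this should open 4 at the terminal carbon to give (R)-1-(3,5-dimethoxyphenyl)pentadecan-2-ol F2. NBS in MeCN at 0 °C should brominate the ring position ortho to the chain and para to a methoxy group, giving (R)-1-(2-bromo-3,5-dimethoxyphenyl)pentadecan-2-ol F3. Intramolecular palladium-catalysed aryl etherification (Pd(OAc)2, 2-(di-tert-butylphosphino)-1,1'-binaphthyl, Cs2CO3, toluene, 80–100 °C) should then close the dihydrofuran ring to 6 without touching the C2'–O bond.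

Step 4. The oxidation may take the ortho course with loss of the 7-methoxy group, the electron-rich arene may couple oxidatively, or the liberated secondary alcohol may be oxidised further. The fallback unmasks the quinone in two stages; it sets out from 6 and comes back at 7. Anodic oxidation of 6 (Pt anode, MeOH containing KOH, undivided cell, 0 °C, constant current) should add two methoxy groups across the para positions. This gives the quinone bisketal (2R)-5,5,7,7a-tetramethoxy-2-tridecyl-2,3,5,7a-tetrahydrobenzofuran F4 as a mixture of C7a epimers. Dilute aqueous acid (1 M HCl in acetone, rt) should then hydrolyse both ketal carbons; the ketal C7a–O bond breaks, not the C2'–O bond, so the (R) hydroxyl of 7 is released.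

Step 5. Pyridine or DMAP may add to the quinone, and base-induced decomposition or ring acetoxylation may compete with O-acylation. The fallback acetylates at the hydroquinone oxidation level; it sets out from 7 and comes back at 8. Na2S2O4 (aq.)/EtOAc should reduce 7 to (R)-2-(2-hydroxypentadecyl)-6-methoxybenzene-1,4-diol F5. Ac2O/pyridine/DMAP should then give the triacetate (R)-1-(2,5-diacetoxy-3-methoxyphenyl)pentadecan-2-yl acetate F6. Pyrrolidine (about 2.5 equiv, CH2Cl2, 0 °C, Ar) should cleave only the two aryl acetates by aminolysis, giving (R)-1-(2,5-dihydroxy-3-methoxyphenyl)pentadecan-2-yl acetate F7. Ag2O in Et2O at rt should reoxidise this hydroquinone to 8.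

**Further compounds**

F1 | step 3 | 3,5-dimethoxyphenylmagnesium bromide | COc1cc(OC)cc([Mg]Br)c1
F2 | step 3 | (R)-1-(3,5-dimethoxyphenyl)pentadecan-2-ol | CCCCCCCCCCCCC[C@@H](O)Cc1cc(OC)cc(OC)c1
F3 | step 3 | (R)-1-(2-bromo-3,5-dimethoxyphenyl)pentadecan-2-ol | CCCCCCCCCCCCC[C@@H](O)Cc1cc(OC)cc(OC)c1Br
F4 | step 4 | (2R)-5,5,7,7a-tetramethoxy-2-tridecyl-2,3,5,7a-tetrahydrobenzofuran (both C7a epimers) | CCCCCCCCCCCCC[C@@H]1CC2=CC(OC)(OC)C=C(OC)C2(OC)O1
F5 | step 5 | (R)-2-(2-hydroxypentadecyl)-6-methoxybenzene-1,4-diol | CCCCCCCCCCCCC[C@@H](O)Cc1cc(O)cc(OC)c1O
F6 | step 5 | (R)-1-(2,5-diacetoxy-3-methoxyphenyl)pentadecan-2-yl acetate | CCCCCCCCCCCCC[C@H](Cc1cc(OC(C)=O)cc(OC)c1OC(C)=O)OC(C)=O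
F7 | step 5 | (R)-1-(2,5-dihydroxy-3-methoxyphenyl)pentadecan-2-yl acetate | CCCCCCCCCCCCC[C@H](Cc1cc(O)cc(OC)c1O)OC(C)=O
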